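## Structural features

The target consists of two rings joined through a single methylene carbon. Ring A is a fully substituted 4-hydroxy-2H-pyran-2-one (O1, lactone carbonyl C2, C3 carrying the bridge, C4–OH, C5–CH3, C6–C2H5). Ring B is a benzene with five substituents (C1' bridge, C2'–OCH3, C3'–H, C4'–OH, C5'–(R)-2-methylbutanoyl, C6'–OH). The only stereocenter is C2 of the acyl chain; it has no stereogenic neighbour, but it lies α to an aryl ketone flanked by two hydroxyl groups, so it can be lost by enolisation under base or strong Lewis acid. The fragile elements are the vinylogous-acid enol and the lactone of ring A, the oxidation-prone trioxygenated ring B, and the methylene bridge, which links two electron-rich rings and can be cleaved or shifted by acid. The real difficulty is the differentiation of ring B: three oxygens in a 1,3,5-relationship of which only C2' is methylated, and two different carbon substituents (C1' and C5') that must each sit between the correct pair of oxygens. The key step exploits the triad C6'(OH)–C1'(carbon)–C2'(OMe): a carbon substituent between a free hydroxyl and a methyl ether is what a vinylketene and a 1-methoxyalkyne deliver, while the C4' oxygen comes separately from the four-carbon partner. All three oxygens are therefore distinguishable from the moment ring B exists, and the stereocenter can be bought and attached after every basic operation.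

## Logic of the disconnections

25 to 24: the O–CH2 bond of an ethyl ether at C4' is cut. The C4' oxygen must stay capped while the acyl group is introduced, so that C6'–OH is the only free phenol and steers the acylation to C5'. The gain is that telling the C4' and C2' oxygens apart reduces to "ortho or para to the ketone". The forward step must cleave an ethyl ether flanking the ketone, spare the methyl ether para to it, and not enolise the stereocenter.

24 to 21 and 23 (from 22): the C5'–C(=O) bond is cut. This keeps the only stereocenter out of all base-mediated chemistry and takes it from the chiral pool. Ring B becomes a simple phenol. The forward step must acylate ortho to C6'–OH (C5') and not at C3', without racemising the acid chloride.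

21 to 20: an O–benzyl bond is cut. The C6' oxygen has to be masked through the oxidation and the enolate chemistry, and a benzyl ether can be removed under neutral conditions that ring A tolerates.

20 to 19: the C3–C4 bond of ring A is cut (intramolecular Claisen). Ring A becomes an acyclic enol ester. The forward step needs the Z geometry and an ester enolate that closes onto the methyl ester faster than it fragments.

19 to 16 and 17 (through 18): the enol O–C(=O) bond, the future O1–C2, is cut. Atoms C4, C5 and C6 of ring A with both alkyl groups are then bought ready-made as 17. The forward step must acylate on oxygen and not on carbon, with the acyloxy group cis to the ester.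

16 to 15 to 13 (through 14): no skeletal bond is cut; the chain terminus is taken back from acid to silyl-protected alcohol and the benzyl ether to the free phenol. The free electron-rich phenol would not survive the oxidation, so the forward sequence must benzylate the phenol selectively in the presence of the primary alcohol.

13 to 4 and 8: the bonds C6'–C1', C2'–C3' and C6'–C5' are cut. Ring B disappears completely and is replaced by a four-carbon and a two-carbon partner that already carry the three oxygens in differentiated form. The forward step requires one orientation of the ketene–alkyne addition.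

8 to 5 and 6; 4 to 1 and 2 (through 3): the C(sp)–CH2 bond of 8 is cut and the ynol ether is traced to a chloroacetal. Two ring bonds of 4 are cut in a ketene–alkyne [2+2] sense. Both precursors come from catalogue chemicals in one step each. Generating 3 and 7 only in solution avoids a ketene generator, trichloroethylene with the dichloroacetylene it forms under base, and isolated methoxyacetylene.

## Other disconnections considered

Alternative 1: The cut runs across C4'–O and C5'–C(=O) at once. Ring B is traced to the aryne A2 (C4'≡C5'), stored as the ortho-silyl aryl triflate A1 with methoxymethyl groups on the C6' and pyranone oxygens, and to the acid 22 itself.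
- Forward key step: CsF would release A2. The carboxylate of 22 would add through oxygen to C4', the aryne carbon remote from the C6' alkoxy group. The aryl anion at C5' would then attack the ester carbonyl through a four-membered transition state, and the O-to-C acyl shift would give A3. Removal of the two acetal groups would finish 25.
- In favour: the C4' hydroxyl and the acyl group arrive together, the C4' oxygen never needs selective unmasking, 22 is used without activation, and no Lewis acid touches the stereocenter. On these points it is better than steps 9 and 10 of the chosen plan. It is its equal in keeping the stereocenter out of all earlier operations.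
- Against: A1 is a hexasubstituted benzene. Its preparation requires the same differentiated ring B plus a silyl group at C5' and a sulfonate at C4', with ring A already present or built next to a base-labile aryl triflate. Protonation of the C5' anion by 22 before the acyl shift would stop at the aryl ester. The hot fluoride/carboxylate medium is basic enough to threaten the α-stereocenter of the product.
- Comparison: structurally it is the more convergent plan. Mechanistically it rests on an acyl migration outrunning proton transfer, where the chosen plan uses two separate, individually precedented events. In step economy the short endgame would probably be paid for by a longer route to A1 and two extra protecting-group operations.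

Alternative 2: The cut is C3–C4 of ring A.
- Forward key step: the acid A4 would be joined through oxygen to 17. LiN(SiMe3)2 would convert the resulting Z enol ester A5 into its ester enolate, which closes onto the methyl ester to give A6.
- In favour: this is the same ring-A closure that the chosen plan adopts in steps 6 and 7, so on ring A the two plans are equal, with the same mechanistic risk (fragmentation of the enolate to a ketene before closure). A6 carries a benzyl ether at C4', removable at the end by neutral hydrogenolysis; in this respect it is better than step 10 for the stereocenter and for the C2' methyl ether.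
- Against: A4 needs three different oxygen substituents and a three-carbon chain between two particular ones. From a symmetrical 1,3,5-trioxygenated benzene this means stepwise, partly statistical etherification and a regioselective C-functionalisation, which is the problem that step 3 settles by construction.
- Comparison: after A6 the same three operations remain as after 20 (free C6'–OH, acylate C5', unmask C4'), so the endgame is of equal length. The overall count would be equal at best and longer if the differentiated arene has to be made. The chosen plan is better on regiochemical certainty of ring B, the alternative on the mildness of the last deprotection.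

Alternative 3: The cuts are C4–C5 and O1–C2 of ring A, leading to the arylmethylmalonyl dichloride A7 and the symmetrical ketone A8.
- Forward key step: the enol of A8 would be C-acylated by one acid chloride function of A7 and the second would capture the enol oxygen, closing ring A to A9. Hydrogenolysis of both benzyl ethers would then give 25.
- In favour: highest convergency, a cheap symmetrical ketone with no regiochemical question, no strong base once the ketone is present, and a neutral final deprotection. On the last two points it is better than the chosen plan, which uses a strong amide base in step 7 (before the stereocenter exists) and BCl3 in step 10.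
- Against: the acyl group and its stereocenter must be installed early and carried through the preparation of A7 (malonate alkylation, saponification, chlorination). The annulation then sets free two equivalents of strong acid at elevated temperature in the presence of benzyl ethers, an electron-rich arene and an enolisable α-stereogenic ketone. The aryl ketone of A7 can itself enolise and compete with A8, and monosubstituted malonyl dichlorides tend to lose acid to chlorocarbonylketenes that oligomerise.
- Comparison: structurally the alternative is more convergent. Mechanistically the chosen plan exposes the stereocenter only to two short Lewis-acid steps, while the alternative exposes it for most of the route. In step economy the two are probably equal.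

Key step: step 3

Assumption: ring A is numbered O1, C2 (C=O), C3 (bridge), C4 (OH), C5 (Me), C6 (Et) and ring B C1' (bridge), C2' (OMe), C3' (H), C4' (OH), C5' (acyl), C6' (OH); compounds 1, 2, 5, 6, 17 and 22 are taken as catalogue chemicals.

## Route

Step 1
Reactants: 1 ethoxyacetylene; 2 acetyl chloride
Product: 4 3-ethoxycyclobut-2-en-1-one, via ketene 3 (not isolated)
Conditions: Et3N (1.3 equiv), Et2O–hexanes, 0 °C to rt, slow addition of 2
Reagents that add atoms: none
Why: Et3N dehydrochlorinates 2 to ketene 3 in the presence of the ynol ether, whose nucleophilic terminal carbon attacks the ketene carbonyl carbon in a stepwise ketene–alkyne [2+2] cycloaddition; making 3 in solution and consuming it at once avoids a ketene generator and any handling of free ketene.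

Step 2
Reactants: 5 2-chloro-1,1-dimethoxyethane; 6 (3-bromopropoxy)(tert-butyl)dimethylsilane
Product: 8 tert-butyl[(5-methoxypent-4-yn-1-yl)oxy]dimethylsilane, via sodium methoxyacetylide 7 (not isolated)
Conditions: NaNH2 (3.1 equiv), liq. NH3, −33 °C; then 6, THF, −33 °C to rt
Reagents that add atoms: none
Why: Three equivalents of NaNH2 effect a double elimination (methanol, then HCl) from 5 and deprotonate the methoxyacetylene formed, and the acetylide is C-alkylated by the primary bromide 6 (SN2) in the same flask, the classical alkoxyacetylide alkylation; this avoids trichloroethylene, the dichloroacetylene it gives with base, and isolation of volatile methoxyacetylene.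

Step 3
Reactants: 4 3-ethoxycyclobut-2-en-1-one; 8 tert-butyl[(5-methoxypent-4-yn-1-yl)oxy]dimethylsilane
Product: 13 2-[3-(tert-butyldimethylsilyloxy)propyl]-5-ethoxy-3-methoxyphenol, via vinylketene 9 (not isolated), via vinylcyclobutenone 10 (not isolated), via dienylketene 11 (not isolated), via cyclohexadienone 12 (not isolated)
Conditions: toluene (0.3 M), 110 °C, sealed vessel, argon; 4 (1.5 equiv) added in portions
Reagents that add atoms: none
Why: On heating, 4 undergoes reversible four-electron electrocyclic opening to vinylketene 9. The ynol ether 8 is polarised so that its chain-bearing carbon is nucleophilic; it bonds to the ketene carbonyl carbon (C6'–C1') and the methoxy-bearing carbon closes onto the ketene α-carbon (C2'–C3'), a regiospecific [2+2] addition giving 10. Compound 10 opens (four-electron, reversible) to dienylketene 11, and the isomer with the ketene and the ethoxyvinyl group cis on the central double bond closes ring B by six-electron disrotatory electrocyclisation (C6'–C5'); tautomerisation of 12 gives 13. The closest known reaction type is the Danheiser benzannulation of cyclobutenones with alkoxy- and siloxyalkynes, which gives resorcinol monoethers of this pattern; a cyclobutenone with a 3-alkoxy group is a less usual member of that class. No stereocenter is created, since the sp3 carbon of 10 is erased on aromatisation. The one selectivity required, the orientation of the [2+2] event, is secured by the donor oxygen of 8, and the methyl ether has no β-hydrogen, so the retro-ene loss of alkene that limits higher alkoxyalkynes on heating cannot occur. The step is an isomerising addition with no by-product, and the silyl ether is inert to the neutral thermal conditions.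

Step 4
Reactants: 13 2-[3-(tert-butyldimethylsilyloxy)propyl]-5-ethoxy-3-methoxyphenol
Product: 15 3-[2-(benzyloxy)-4-ethoxy-6-methoxyphenyl]propan-1-ol, via diol 14 (not isolated)
Conditions: Bu4NF (1.1 equiv), THF, 0 °C to rt; then BnBr (1.2 equiv), rt
Reagents that add atoms: benzyl bromide, BrCc1ccccc1
Why: Fluoride cleaves the Si–O bond and the alkoxide set free is protonated by the more acidic phenol, so the tetrabutylammonium phenoxide of 14 is the only strong nucleophile present when BnBr is added (Williamson ether synthesis); the primary alcohol is not benzylated, and the phenol must be masked before the oxidation of step 5.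

Step 5
Reactants: 15 3-[2-(benzyloxy)-4-ethoxy-6-methoxyphenyl]propan-1-ol
Product: 16 3-[2-(benzyloxy)-4-ethoxy-6-methoxyphenyl]propanoic acid
Conditions: TEMPO (0.2 equiv), PhI(OAc)2 (2.2 equiv), MeCN–H2O (1:1), rt
Reagents that add atoms: water, O
Why: Oxoammonium-mediated oxidation (TEMPO catalysis with PhI(OAc)2 as terminal oxidant) takes the primary alcohol through the aldehyde hydrate to the acid; the medium contains no electrophilic halogen and no hexavalent chromium that would attack the trialkoxybenzene ring, and the benzyl ether is inert.

Step 6
Reactants: 16 3-[2-(benzyloxy)-4-ethoxy-6-methoxyphenyl]propanoic acid; 17 methyl 2-methyl-3-oxopentanoate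
Product: 19 methyl (2Z)-3-({3-[2-(benzyloxy)-4-ethoxy-6-methoxyphenyl]propanoyl}oxy)-2-methylpent-2-enoate, via acid chloride 18 (not isolated)
Conditions: 16, Me2C=C(Cl)NMe2 (1.05 equiv), CH2Cl2, 0 °C to rt; then added to 17 + NaH (1.1 equiv), THF, 0 °C
Reagents that add atoms: none
Why: The chloroenamine converts 16 into 18 under neutral conditions without a formamide-derived chloroiminium species that could formylate the electron-rich ring; the chelated sodium enolate of 17 is acylated on oxygen (acylation on carbon would create a quaternary centre), and the chelate places the acyloxy group cis to the ester, giving the Z enol ester needed for ring closure.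

Step 7
Reactants: 19 methyl (2Z)-3-({3-[2-(benzyloxy)-4-ethoxy-6-methoxyphenyl]propanoyl}oxy)-2-methylpent-2-enoate
Product: 20 3-{[2-(benzyloxy)-4-ethoxy-6-methoxyphenyl]methyl}-6-ethyl-4-hydroxy-5-methyl-2H-pyran-2-one
Conditions: LiN(SiMe3)2 (2.3 equiv), THF, −78 to 0 °C; aq. HCl
Reagents that add atoms: none
Why: The amide base forms the ester enolate α to the acyloxy carbonyl, which attacks the cis-disposed methyl ester in an intramolecular Claisen (Dieckmann-type) condensation forming C3–C4; loss of methoxide and deprotonation to the stabilised pyranon-4-olate drive the closure, the principle by which O-acylsalicylates give 4-hydroxycoumarins.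

Step 8
Reactants: 20 3-{[2-(benzyloxy)-4-ethoxy-6-methoxyphenyl]methyl}-6-ethyl-4-hydroxy-5-methyl-2H-pyran-2-one
Product: 21 3-[(4-ethoxy-2-hydroxy-6-methoxyphenyl)methyl]-6-ethyl-4-hydroxy-5-methyl-2H-pyran-2-one
Conditions: H2 (1 atm), 10% Pd/C, EtOAc, rt
Reagents that add atoms: none
Why: Hydrogenolysis of the aryl benzyl ether is neutral and leaves the tetrasubstituted pyranone double bonds, the alkyl aryl ethers and the lactone untouched; it frees C6'–OH as the only phenol of ring B.

Step 9
Reactants: 21 3-[(4-ethoxy-2-hydroxy-6-methoxyphenyl)methyl]-6-ethyl-4-hydroxy-5-methyl-2H-pyran-2-one; 22 (R)-2-methylbutanoic acid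
Product: 24 3-({4-ethoxy-2-hydroxy-6-methoxy-3-[(2R)-2-methylbutanoyl]phenyl}methyl)-6-ethyl-4-hydroxy-5-methyl-2H-pyran-2-one, via acid chloride 23 (not isolated)
Conditions: 22 (2.2 equiv), Me2C=C(Cl)NMe2 (2.2 equiv), CH2Cl2, 0 °C to rt; then 21, TiCl4 (3.5 equiv), CH2Cl2, −20 to 0 °C; NaHCO3, aq. MeOH work-up
Reagents that add atoms: none
Why: Acid chloride 23 is formed without base, so no ketene pathway to racemisation is open, and it is transferred to the titanium phenoxide of 21: Friedel–Crafts acylation delivered ortho to the O–Ti bond (a Fries-type transfer within the complex) goes to C5', the only free position next to C6'–O, while C3' lies para and is flanked by two alkoxy groups; any ester formed at the pyranone oxygen is cleaved in the methanolic work-up, and the stereocenter is carried over unchanged from 22 because no bond to it is broken.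

Step 10
Reactants: 24 3-({4-ethoxy-2-hydroxy-6-methoxy-3-[(2R)-2-methylbutanoyl]phenyl}methyl)-6-ethyl-4-hydroxy-5-methyl-2H-pyran-2-one
Product: 25 3-({2,4-dihydroxy-6-methoxy-3-[(2R)-2-methylbutanoyl]phenyl}methyl)-6-ethyl-4-hydroxy-5-methyl-2H-pyran-2-one
Conditions: BCl3 (4 equiv), CH2Cl2, −78 to 0 °C; then H2O
Reagents that add atoms: none
Why: BCl3 binds the ketone oxygen and the flanking C4' ethoxy oxygen in a six-membered chelate and chloride removes the ethyl group (SN2), the usual selective cleavage of ethers ortho to an aryl carbonyl; the C2' methyl ether is para to the ketone, cannot chelate and should be inert to BCl3 at or below 0 °C, and the absence of base keeps the α-stereocenter intact.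

## Compound list

1 | ethoxyacetylene | CCOC#C | starting material
2 | acetyl chloride | CC(=O)Cl | starting material
3 | ketene (ethenone) | C=C=O | intermediate
4 | 3-ethoxycyclobut-2-en-1-one | CCOC1=CC(=O)C1 | intermediate
5 | 2-chloro-1,1-dimethoxyethane | COC(CCl)OC | starting material
6 | (3-bromopropoxy)(tert-butyl)dimethylsilane | CC(C)(C)[Si](C)(C)OCCCBr | starting material
7 | sodium methoxyacetylide | [Na+].[C-]#COC | intermediate
8 | tert-butyl[(5-methoxypent-4-yn-1-yl)oxy]dimethylsilane | COC#CCCCO[Si](C)(C)C(C)(C)C | intermediate
9 | 3-ethoxybuta-1,3-dien-1-one | C=C(OCC)C=C=O | intermediate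
10 | 2-[3-(tert-butyldimethylsilyloxy)propyl]-4-(1-ethoxyethenyl)-3-methoxycyclobut-2-en-1-one (racemic) | CCOC(=C)C1C(=O)C(CCCO[Si](C)(C)C(C)(C)C)=C1OC | intermediate
11 | (3E)-2-[3-(tert-butyldimethylsilyloxy)propyl]-5-ethoxy-3-methoxyhexa-1,3,5-trien-1-one | O=C=C(CCCO[Si](C)(C)C(C)(C)C)/C(OC)=C\C(OCC)=C | intermediate
12 | 2-[3-(tert-butyldimethylsilyloxy)propyl]-5-ethoxy-3-methoxycyclohexa-2,4-dien-1-one | CCOC1=CC(OC)=C(CCCO[Si](C)(C)C(C)(C)C)C(=O)C1 | intermediate
13 | 2-[3-(tert-butyldimethylsilyloxy)propyl]-5-ethoxy-3-methoxyphenol | CCOc1cc(O)c(CCCO[Si](C)(C)C(C)(C)C)c(OC)c1 | intermediate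
14 | 5-ethoxy-2-(3-hydroxypropyl)-3-methoxyphenol | CCOc1cc(O)c(CCCO)c(OC)c1 | intermediate
15 | 3-[2-(benzyloxy)-4-ethoxy-6-methoxyphenyl]propan-1-ol | CCOc1cc(OCc2ccccc2)c(CCCO)c(OC)c1 | intermediate
16 | 3-[2-(benzyloxy)-4-ethoxy-6-methoxyphenyl]propanoic acid | CCOc1cc(OCc2ccccc2)c(CCC(=O)O)c(OC)c1 | intermediate
17 | methyl 2-methyl-3-oxopentanoate (racemic) | CCC(=O)C(C)C(=O)OC | starting material
18 | 3-[2-(benzyloxy)-4-ethoxy-6-methoxyphenyl]propanoyl chloride | CCOc1cc(OCc2ccccc2)c(CCC(=O)Cl)c(OC)c1 | intermediate
19 | methyl (2Z)-3-({3-[2-(benzyloxy)-4-ethoxy-6-methoxyphenyl]propanoyl}oxy)-2-methylpent-2-enoate | CC/C(OC(=O)CCc1c(OCc2ccccc2)cc(OCC)cc1OC)=C(C)/C(=O)OC | intermediate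
20 | 3-{[2-(benzyloxy)-4-ethoxy-6-methoxyphenyl]methyl}-6-ethyl-4-hydroxy-5-methyl-2H-pyran-2-one | CCc1oc(=O)c(Cc2c(OC)cc(OCC)cc2OCc2ccccc2)c(O)c1C | intermediate
21 | 3-[(4-ethoxy-2-hydroxy-6-methoxyphenyl)methyl]-6-ethyl-4-hydroxy-5-methyl-2H-pyran-2-one | CCc1oc(=O)c(Cc2c(OC)cc(OCC)cc2O)c(O)c1C | intermediate
22 | (R)-2-methylbutanoic acid | CC[C@@H](C)C(=O)O | starting material
23 | (R)-2-methylbutanoyl chloride | CC[C@@H](C)C(=O)Cl | intermediate
24 | 3-({4-ethoxy-2-hydroxy-6-methoxy-3-[(2R)-2-methylbutanoyl]phenyl}methyl)-6-ethyl-4-hydroxy-5-methyl-2H-pyran-2-one | CCc1oc(=O)c(Cc2c(OC)cc(OCC)c(C(=O)[C@H](C)CC)c2O)c(O)c1C | intermediate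
25 | 3-({2,4-dihydroxy-6-methoxy-3-[(2R)-2-methylbutanoyl]phenyl}methyl)-6-ethyl-4-hydroxy-5-methyl-2H-pyran-2-one (CNP0199908.1) | CCc1oc(=O)c(Cc2c(OC)cc(O)c(C(=O)[C@H](C)CC)c2O)c(O)c1C | target

## Step count and least certain steps

Total step count: 10. Longest linear sequence: 9 steps (steps 2 to 10, from 5 and 6 to 25); step 1 is a one-step side branch that joins at step 3.

Step 3 (key step). The most likely failure is a slow four-electron opening of 4, because the vinylogous-ester conjugation of the 3-ethoxy group must be given up. This could force temperatures at which 9 is consumed by self-addition or by acylating the product phenol before it meets 8. Ester formation with the product could be reversed by brief treatment of the crude material with K2CO3 in methanol. The fallback changes how the vinylketene is made; it sets out from 8 and returns at 13. Commercial ethyl (2E)-3-ethoxybut-2-enoate would be saponified (LiOH, aqueous THF) to (2E)-3-ethoxybut-2-enoic acid F1. Its sodium salt would be converted with oxalyl chloride into (2E)-3-ethoxybut-2-enoyl chloride F2. Slow addition of F2 to 8 and Et3N in CH2Cl2 at 0 °C would generate 9 by 1,4-dehydrochlorination, so that 10 forms at or below room temperature. Mild heating in toluene (80 °C) would then take 10 through 11 and 12 to 13.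

Step 2. The displacement on the lipophilic bromide by the acetylide in ammonia may be slow, leaving room for elimination or amination of 6 and for polymerisation of the acetylide on warming. The fallback makes the C–C bond by opening a strained ether instead of displacing a halide; it sets out from 5 and returns at 8. LiNEt2 (3 equiv) in THF would convert 5 into lithium methoxyacetylide F3. In the presence of BF3·OEt2 at −78 °C, F3 would open oxetane to 5-methoxypent-4-yn-1-ol F4. Silylation with tert-butyldimethylsilyl chloride and imidazole would give 8.

Step 7 (with the geometry set in step 6). The ester enolate may fragment into a ketene and the enolate of 17 before it closes, deprotonation may occur at the allylic ethyl group, and any E enol ester from step 6 cannot cyclise. The fallback builds the open-chain tricarbonyl compound by intermolecular Claisen chemistry; it sets out from 16 and returns at 20.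
- Methylation (MeI, K2CO3) would give methyl 3-[2-(benzyloxy)-4-ethoxy-6-methoxyphenyl]propanoate F5.
- Its lithium enolate (LiN(iPr)2, 2 equiv) would be acylated with propanoyl chloride to methyl 2-{[2-(benzyloxy)-4-ethoxy-6-methoxyphenyl]methyl}-3-oxopentanoate F6.
- The dianion of F6 (NaH, then n-BuLi) would be acylated at the γ-carbon with N-methoxy-N-methylpropanamide to methyl 2-{[2-(benzyloxy)-4-ethoxy-6-methoxyphenyl]methyl}-4-methyl-3,5-dioxoheptanoate F7.
- DBU in toluene at reflux would lactonise F7 to 20.

Step 9. Three processes threaten this step: electrophilic attack at C3' in competition with C5', acid-promoted cleavage or migration of the methylene bridge between the two electron-rich rings, and erosion of configuration through enolisation of Lewis-acid-bound acyl species. The fallback attaches the acyl group to the C6' oxygen first and then moves it intramolecularly; it sets out from 21 and returns at 24. Compound 21 with 23 (2.2 equiv, pyridine, CH2Cl2) would give 5-ethoxy-2-({6-ethyl-5-methyl-4-[(2R)-2-methylbutanoyloxy]-2-oxo-2H-pyran-3-yl}methyl)-3-methoxyphenyl (2R)-2-methylbutanoate F8. Brief methanolysis (MeOH, NaHCO3) would remove the much more labile pyranone enol ester and leave 5-ethoxy-2-[(6-ethyl-4-hydroxy-5-methyl-2-oxo-2H-pyran-3-yl)methyl]-3-methoxyphenyl (2R)-2-methylbutanoate F9. A Fries rearrangement of F9 with catalytic Sc(OTf)3 in toluene would deliver the acyl group from the C6' oxygen to the adjacent C5' and give 24.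

Step 10. The ketone oxygen is already engaged in a chelate with the boron bound to the C6' oxygen, so cleavage of the ethyl ether may be incomplete. Forcing conditions would then risk loss of the C2' methyl ether or epimerisation. The fallback caps the C6' oxygen so that the ketone is free to chelate with the ethoxy oxygen; it sets out from 24 and returns at 25. Acetylation (Ac2O, Et3N, cat. DMAP) would give 2-[(4-acetoxy-6-ethyl-5-methyl-2-oxo-2H-pyran-3-yl)methyl]-5-ethoxy-3-methoxy-6-[(2R)-2-methylbutanoyl]phenyl acetate F10. BCl3 (1.5 equiv, CH2Cl2, −78 to −20 °C) would then cleave the now singly chelated ethyl ether to 2-[(4-acetoxy-6-ethyl-5-methyl-2-oxo-2H-pyran-3-yl)methyl]-5-hydroxy-3-methoxy-6-[(2R)-2-methylbutanoyl]phenyl acetate F11. K2CO3 in methanol at 0 °C would remove both acetates to give 25.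

## Further compounds

F1 | step 3 | (2E)-3-ethoxybut-2-enoic acid | CCO/C(C)=C/C(=O)O
F2 | step 3 | (2E)-3-ethoxybut-2-enoyl chloride | CCO/C(C)=C/C(=O)Cl
F3 | step 2 | lithium methoxyacetylide | [Li+].[C-]#COC
F4 | step 2 | 5-methoxypent-4-yn-1-ol | COC#CCCCO
F5 | step 7 | methyl 3-[2-(benzyloxy)-4-ethoxy-6-methoxyphenyl]propanoate | COC(=O)CCc1c(OCc2ccccc2)cc(OCC)cc1OC
F6 | step 7 | methyl 2-{[2-(benzyloxy)-4-ethoxy-6-methoxyphenyl]methyl}-3-oxopentanoate | CCC(=O)C(Cc1c(OCc2ccccc2)cc(OCC)cc1OC)C(=O)OC
F7 | step 7 | methyl 2-{[2-(benzyloxy)-4-ethoxy-6-methoxyphenyl]methyl}-4-methyl-3,5-dioxoheptanoate | CCC(=O)C(C)C(=O)C(Cc1c(OCc2ccccc2)cc(OCC)cc1OC)C(=O)OC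
F8 | step 9 | 5-ethoxy-2-({6-ethyl-5-methyl-4-[(2R)-2-methylbutanoyloxy]-2-oxo-2H-pyran-3-yl}methyl)-3-methoxyphenyl (2R)-2-methylbutanoate | CCc1oc(=O)c(Cc2c(OC)cc(OCC)cc2OC(=O)[C@H](C)CC)c(OC(=O)[C@H](C)CC)c1C
F9 | step 9 | 5-ethoxy-2-[(6-ethyl-4-hydroxy-5-methyl-2-oxo-2H-pyran-3-yl)methyl]-3-methoxyphenyl (2R)-2-methylbutanoate | CCc1oc(=O)c(Cc2c(OC)cc(OCC)cc2OC(=O)[C@H](C)CC)c(O)c1C
F10 | step 10 | 2-[(4-acetoxy-6-ethyl-5-methyl-2-oxo-2H-pyran-3-yl)methyl]-5-ethoxy-3-methoxy-6-[(2R)-2-methylbutanoyl]phenyl acetate | CCc1oc(=O)c(Cc2c(OC)cc(OCC)c(C(=O)[C@H](C)CC)c2OC(C)=O)c(OC(C)=O)c1C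
F11 | step 10 | 2-[(4-acetoxy-6-ethyl-5-methyl-2-oxo-2H-pyran-3-yl)methyl]-5-hydroxy-3-methoxy-6-[(2R)-2-methylbutanoyl]phenyl acetate | CCc1oc(=O)c(Cc2c(OC)cc(O)c(C(=O)[C@H](C)CC)c2OC(C)=O)c(OC(C)=O)c1C
A1 | alternative 1 | 4-{[6-ethyl-4-(methoxymethoxy)-5-methyl-2-oxo-2H-pyran-3-yl]methyl}-5-methoxy-3-(methoxymethoxy)-2-(trimethylsilyl)phenyl trifluoromethanesulfonate | CCc1oc(=O)c(Cc2c(OC)cc(OS(=O)(=O)C(F)(F)F)c([Si](C)(C)C)c2OCOC)c(OCOC)c1C
A2 | alternative 1 | 3-{[6-methoxy-2-(methoxymethoxy)-3,4-didehydrophenyl]methyl}-6-ethyl-4-(methoxymethoxy)-5-methyl-2H-pyran-2-one (aryne) | CCc1oc(=O)c(CC2=C(OCOC)C#CC=C2OC)c(OCOC)c1C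
A3 | alternative 1 | 3-({4-hydroxy-6-methoxy-2-(methoxymethoxy)-3-[(2R)-2-methylbutanoyl]phenyl}methyl)-6-ethyl-4-(methoxymethoxy)-5-methyl-2H-pyran-2-one | CCc1oc(=O)c(Cc2c(OC)cc(O)c(C(=O)[C@H](C)CC)c2OCOC)c(OCOC)c1C
A4 | alternative 2 | 3-[4-(benzyloxy)-2-methoxy-6-(methoxymethoxy)phenyl]propanoic acid | OC(=O)CCc1c(OC)cc(OCc2ccccc2)cc1OCOC
A5 | alternative 2 | methyl (2Z)-3-({3-[4-(benzyloxy)-2-methoxy-6-(methoxymethoxy)phenyl]propanoyl}oxy)-2-methylpent-2-enoate | CC/C(OC(=O)CCc1c(OC)cc(OCc2ccccc2)cc1OCOC)=C(C)/C(=O)OC
A6 | alternative 2 | 3-{[4-(benzyloxy)-2-methoxy-6-(methoxymethoxy)phenyl]methyl}-6-ethyl-4-hydroxy-5-methyl-2H-pyran-2-one | CCc1oc(=O)c(Cc2c(OC)cc(OCc3ccccc3)cc2OCOC)c(O)c1C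
A7 | alternative 3 | 2-({2,4-bis(benzyloxy)-6-methoxy-3-[(2R)-2-methylbutanoyl]phenyl}methyl)propanedioyl dichloride | ClC(=O)C(Cc1c(OC)cc(OCc2ccccc2)c(C(=O)[C@H](C)CC)c1OCc1ccccc1)C(Cl)=O
A8 | alternative 3 | pentan-3-one | CCC(=O)CC
A9 | alternative 3 | 3-({2,4-bis(benzyloxy)-6-methoxy-3-[(2R)-2-methylbutanoyl]phenyl}methyl)-6-ethyl-4-hydroxy-5-methyl-2H-pyran-2-one | CCc1oc(=O)c(Cc2c(OC)cc(OCc3ccccc3)c(C(=O)[C@H](C)CC)c2OCc2ccccc2)c(O)c1C
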